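**Strategy.** The cyclohexene (C1 = CH carrying the side chain, C2/C3 = oxirane carbons, C4=C5, C6 = quaternary pyrone-bearing carbon) is disconnected at C1–C6 by an oxy-Cope transform. The key step is an anionic oxy-Cope rearrangement of a different six-membered ring: an epoxycyclohexenol whose quaternary carbon (future C4) carries the (E)-2-pyronylpropenyl arm (future C5=C6) cis to the oxirane. In one operation that ring opens, C1–C6 closes the cyclohexene, C4=C5 forms, C1 and C6 are set and an acetaldehyde arm appears. The step exploits the δ,ε-unsaturated carbonyl relationship between ring alkene C4=C5 and the side-chain carbinol carbon; both carbinol epimers of the precursor converge. Methylenation and a syn-aldol finish.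

Key step: step 12

Remark (assumption on the chemistry): the (R)-auxiliary 8 in step 5 and (+)-Ipc2BOTf in step 14 are taken to induce the configurations drawn; if either induction runs the other way, the enantiomeric reagent is used and nothing else changes.

## Route

Step 1
Reactants: 1 methyl 2-methyl-3-oxopentanoate; 2 N-methoxy-N-methylpropanamide
Product: 4 methyl 2,4-dimethyl-3,5-dioxoheptanoate, via sodium lithium dianion 3 (not isolated)
Conditions: NaH, THF, 0 °C; n-BuLi, 0 °C; 2, −78 to 0 °C; aq. HCl
Reagents that add atoms: none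
Why: γ-Acylation of a β-keto ester dianion at its more reactive terminal carbanion, with the Weinreb amide stopping at mono-acylation.

Step 2
Reactants: 4 methyl 2,4-dimethyl-3,5-dioxoheptanoate
Product: 5 6-ethyl-4-hydroxy-3,5-dimethyl-2H-pyran-2-one
Conditions: DBU, toluene, reflux; aq. HCl
Reagents that add atoms: none
Why: Base-promoted enol lactonisation of the 3,5-diketo ester closes the 4-hydroxy-2-pyranone ring with loss of methanol.

Step 3
Reactants: 5 6-ethyl-4-hydroxy-3,5-dimethyl-2H-pyran-2-one
Product: 6 6-ethyl-2-methoxy-3,5-dimethyl-4H-pyran-4-one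
Conditions: MeOTf, CH2Cl2, rt; aq. NaHCO3
Reagents that add atoms: methyl triflate COS(=O)(=O)C(F)(F)F
Why: O-Alkylation of the hydroxypyranone by a hard methylating agent at the lactone carbonyl oxygen should give the 2-methoxy-4-pyranone after neutralisation.

Step 4
Reactants: 7 2-methoxy-5-methylbenzoic acid; 8 (R)-2-(methoxymethyl)pyrrolidine
Product: 10 chiral benzamide of 7 and 8, via acid chloride 9 (not isolated)
Conditions: (COCl)2, cat. DMF, CH2Cl2, rt; 8, Et3N, 0 °C to rt
Reagents that add atoms: none
Why: Amide formation through the acid chloride (Schotten–Baumann type acylation) is routine for hindered benzoic acids.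

Step 5
Reactants: 10 chiral benzamide
Product: 12 (1S)-2-methoxy-1,5-dimethylcyclohexa-2,5-diene-1-carboxamide of 8, via potassium amide enolate 11 (not isolated)
Conditions: K, NH3(l), t-BuOH (1 equiv), THF, −78 °C; MeI, −78 °C
Reagents that add atoms: iodomethane CI
Why: Birch reductive alkylation: the chelated amide enolate 11 is methylated on the face left open by the auxiliary, which sets the quaternary carbon that later transfers its chirality to C1 and C6.

Step 6
Reactants: 12 Birch alkylation product
Product: 14 (2R)-2-(hydroxymethyl)-2,4-dimethylcyclohex-3-en-1-one, via dienyl methanol 13 (not isolated)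
Conditions: LiEt3BH, THF, 0 °C to rt; 1 M HCl, THF, rt
Reagents that add atoms: water O
Why: Hydride reduction of the tertiary amide with C–N cleavage gives the primary alcohol and frees the auxiliary, and the acidic work-up hydrolyses the methyl enol ether; the alkene cannot move into conjugation past the quaternary carbon.

Step 7
Reactants: 14 hydroxy ketone
Product: 15 (1R,2S,6S)-2-(hydroxymethyl)-2,6-dimethyl-7-oxabicyclo[4.1.0]heptan-3-one
Conditions: cat. VO(acac)2, t-BuOOH, CH2Cl2, 0 °C to rt
Reagents that add atoms: tert-butyl hydroperoxide CC(C)(C)OO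
Why: Hydroxyl-directed epoxidation of a homoallylic alcohol delivers oxygen syn to CH2OH, which sets both oxirane carbons cis to the carbon that becomes the propenyl arm.

Step 8
Reactants: 15 epoxy hydroxy ketone
Product: 16 (1R,2R,6S)-2,6-dimethyl-3-oxo-7-oxabicyclo[4.1.0]heptane-2-carbaldehyde
Conditions: Dess–Martin periodinane, NaHCO3, CH2Cl2, 0 °C to rt
Reagents that add atoms: none
Why: Dess–Martin oxidation under buffered conditions; the product is a non-enolisable keto aldehyde, so nothing can epimerise.

Step 9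
Reactants: 16 keto aldehyde; 6 6-ethyl-2-methoxy-3,5-dimethyl-4H-pyran-4-one
Product: 20 (1R,2S,6S)-2-[(1E)-2-(6-methoxy-3,5-dimethyl-4-oxo-4H-pyran-2-yl)prop-1-enyl]-2,6-dimethyl-7-oxabicyclo[4.1.0]heptan-3-one, via lithiated pyrone 17 (not isolated), via lithium aldolate 18 (not isolated), via mesylate 19 (not isolated)
Conditions: 6, LiN(SiMe3)2, THF, −78 °C; 16, −78 °C; MsCl, −78 to 0 °C; DBU, rt
Reagents that add atoms: none
Why: Vinylogous aldol addition of the laterally lithiated pyrone to the aldehyde (faster than to the hindered ketone), then mesylation and E1cB elimination through the only acidic β-hydrogen; both aldol diastereomers converge on the (E)-alkene with the pyrone trans to the quaternary carbon.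

Step 10
Reactants: 20 alkenyl epoxy ketone
Product: 22 (1R,2S,6S)-enone (7-oxabicyclo[4.1.0]hept-4-en-3-one) carrying the same substituents, via lithium enolate 21 (not isolated)
Conditions: LiN(i-Pr)2, THF, −78 °C; PhS(Cl)=N-t-Bu, −78 °C
Reagents that add atoms: none
Why: Mukaiyama dehydrogenation: the only enolisable position is sulfenylated and the sulfilimine undergoes syn-elimination at low temperature; the oxirane carbon next to the new alkene is quaternary, so no vinylogous elimination is available.

Step 11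
Reactants: 22 epoxy enone
Product: 23 (1R,2R,6S)-allylic alcohol (hept-4-en-3-ol), mixture of carbinol epimers
Conditions: NaBH4, CeCl3·7H2O, MeOH, −40 °C
Reagents that add atoms: none
Why: Luche 1,2-reduction of the enone; the pyranone carbonyl is a vinylogous ester and inert, and the carbinol configuration does not matter because this carbon becomes the aldehyde carbon.

Step 12
Reactants: 23 epoxycyclohexenol
Product: 26 2-[(1R,4R,5R,6S)-4-(6-methoxy-3,5-dimethyl-4-oxo-4H-pyran-2-yl)-2,4,6-trimethyl-7-oxabicyclo[4.1.0]hept-2-en-5-yl]acetaldehyde, via potassium alkoxide 24 (not isolated), via potassium enolate 25 (not isolated)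
Conditions: KN(SiMe3)2, 18-crown-6, THF, −78 to 0 °C; AcOH, −78 °C
Reagents that add atoms: none
Why: KN(SiMe3)2 converts 23 into alkoxide 24, whose oxyanion weakens the bond between the carbinol carbon and the quaternary carbon so that a charge-accelerated [3,3] shift across the 1,5-diene (propenyl C=C, quaternary carbon, carbinol carbon, ring CH=CH) forms C1–C6 while the old ring opens to enolate 25, protonated to 26. The closest known reaction type is the anionic oxy-Cope rearrangement of 1,5-dien-3-ols through a ring-enforced boat transition state. The cyclohexene is closed by suprafacial sigmatropic bond formation between the propenyl terminus and the ring alkene carbon, with the oxirane-fused C2–C3 bond as the tether, so C4=C5 can only come out cis. C1 is controlled by the quaternary stereocentre: the arm reaches the ring alkene only on its own face, the face of the oxirane oxygen, which leaves the CH2CHO arm trans to the oxirane. C6 is controlled by the (E) geometry of the propenyl group, which in the boat array puts the pyrone cis to the CH2CHO arm and the methyl on the oxirane face. The step needs the [3,3] path to outrun heterolytic cleavage to a pyrone-stabilised allyl anion that could open the oxirane by β-elimination; the cis tether that holds C6 over C1, the poor overlap of the oxirane C–O bonds with the breaking bond and the low temperature should secure this, and both epimers of 23 give the same 26.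

Step 13
Reactants: 26 aldehyde
Product: 28 2-[(1R,4R,5S,6S)-4-(6-methoxy-3,5-dimethyl-4-oxo-4H-pyran-2-yl)-2,4,6-trimethyl-7-oxabicyclo[4.1.0]hept-2-en-5-yl]prop-2-enal, via Mannich base 27 (not isolated)
Conditions: Me2N=CH2+ I−, Et3N, CH2Cl2, rt
Reagents that add atoms: N,N-dimethylmethyleneiminium iodide C=[N+](C)C.[I-]
Why: Eschenmoser methylenation: Mannich reaction at the only α-CH2 followed by β-elimination of dimethylamine gives the 2-substituted acrolein without touching any stereocentre (the changed descriptor is a priority effect only).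

Step 14
Reactants: 28 enal; 29 pentan-3-one
Product: 31 target, 2-methoxy-3,5-dimethyl-6-[(1R,4R,5R,6S)-5-[(3R,4R)-3-hydroxy-4-methyl-5-oxohept-1-en-2-yl]-2,4,6-trimethyl-7-oxabicyclo[4.1.0]hept-2-en-4-yl]-4H-pyran-4-one, via boron aldolate 30 (not isolated)
Conditions: 29, (+)-Ipc2BOTf, i-Pr2NEt, CH2Cl2, −78 °C; 28, −78 to −20 °C; H2O2, MeOH, pH 7 buffer, 0 °C
Reagents that add atoms: none
Why: Paterson aldol: the (Z)-boron enolate of pentan-3-one adds through a chair Zimmerman–Traxler transition state to give the syn aldol, and the isopinocampheyl ligands select the aldehyde re face, which sets the (3R,4R) pair under reagent control.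

## Compound list

1 | methyl 2-methyl-3-oxopentanoate | CCC(=O)C(C)C(=O)OC | starting material
2 | N-methoxy-N-methylpropanamide | CCC(=O)N(C)OC | starting material
3 | sodium lithium dianion of 1 (at C2 and C4) | [Na+].[Li+].C[CH-]C(=O)[C-](C)C(=O)OC | intermediate
4 | methyl 2,4-dimethyl-3,5-dioxoheptanoate | CCC(=O)C(C)C(=O)C(C)C(=O)OC | intermediate
5 | 6-ethyl-4-hydroxy-3,5-dimethyl-2H-pyran-2-one | CCc1oc(=O)c(C)c(O)c1C | intermediate
6 | 6-ethyl-2-methoxy-3,5-dimethyl-4H-pyran-4-one | CCc1oc(OC)c(C)c(=O)c1C | intermediate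
7 | 2-methoxy-5-methylbenzoic acid | COc1ccc(C)cc1C(=O)O | starting material
8 | (R)-2-(methoxymethyl)pyrrolidine | COC[C@H]1CCCN1 | starting material
9 | 2-methoxy-5-methylbenzoyl chloride | COc1ccc(C)cc1C(Cl)=O | intermediate
10 | (2-methoxy-5-methylphenyl)[(2R)-2-(methoxymethyl)pyrrolidin-1-yl]methanone | COC[C@H]1CCCN1C(=O)c1cc(C)ccc1OC | intermediate
11 | potassium amide enolate from Birch reduction of 10 | COC1=CCC(C)=CC1=C([O-])N1CCC[C@@H]1COC.[K+] | intermediate
12 | [(1S)-2-methoxy-1,5-dimethylcyclohexa-2,5-dien-1-yl][(2R)-2-(methoxymethyl)pyrrolidin-1-yl]methanone | C[C@]1(C(=O)N2CCC[C@@H]2COC)C=C(C)CC=C1OC | intermediate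
13 | [(1R)-2-methoxy-1,5-dimethylcyclohexa-2,5-dien-1-yl]methanol | C[C@]1(CO)C=C(C)CC=C1OC | intermediate
14 | (2R)-2-(hydroxymethyl)-2,4-dimethylcyclohex-3-en-1-one | C[C@]1(CO)C=C(C)CCC1=O | intermediate
15 | (1R,2S,6S)-2-(hydroxymethyl)-2,6-dimethyl-7-oxabicyclo[4.1.0]heptan-3-one (oxirane cis to CH2OH) | C[C@]1(CO)[C@H]2O[C@@]2(C)CCC1=O | intermediate
16 | (1R,2R,6S)-2,6-dimethyl-3-oxo-7-oxabicyclo[4.1.0]heptane-2-carbaldehyde | C[C@]1(C=O)[C@H]2O[C@@]2(C)CCC1=O | intermediate
17 | lithium salt of 6 deprotonated at the ethyl CH2 | [Li+].C[CH-]c1oc(OC)c(C)c(=O)c1C | intermediate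
18 | lithium aldolate of 17 and 16 (new centres as a mixture) | [Li+].[O-]C(C(C)c1oc(OC)c(C)c(=O)c1C)[C@@]1(C)[C@H]2O[C@@]2(C)CCC1=O | intermediate
19 | methanesulfonate of the aldol adduct (new centres as a mixture) | CS(=O)(=O)OC(C(C)c1oc(OC)c(C)c(=O)c1C)[C@@]1(C)[C@H]2O[C@@]2(C)CCC1=O | intermediate
20 | (1R,2S,6S)-2-[(1E)-2-(6-methoxy-3,5-dimethyl-4-oxo-4H-pyran-2-yl)prop-1-enyl]-2,6-dimethyl-7-oxabicyclo[4.1.0]heptan-3-one | C/C(c1oc(OC)c(C)c(=O)c1C)=C\[C@@]1(C)[C@H]2O[C@@]2(C)CCC1=O | intermediate
21 | lithium enolate of 20 | C/C(c1oc(OC)c(C)c(=O)c1C)=C\[C@@]1(C)[C@H]2O[C@@]2(C)CC=C1[O-].[Li+] | intermediate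
22 | (1R,2S,6S)-2-[(1E)-2-(6-methoxy-3,5-dimethyl-4-oxo-4H-pyran-2-yl)prop-1-enyl]-2,6-dimethyl-7-oxabicyclo[4.1.0]hept-4-en-3-one | C/C(c1oc(OC)c(C)c(=O)c1C)=C\[C@@]1(C)[C@H]2O[C@@]2(C)C=CC1=O | intermediate
23 | (1R,2R,6S)-2-[(1E)-2-(6-methoxy-3,5-dimethyl-4-oxo-4H-pyran-2-yl)prop-1-enyl]-2,6-dimethyl-7-oxabicyclo[4.1.0]hept-4-en-3-ol, both C3 epimers | C/C(c1oc(OC)c(C)c(=O)c1C)=C\[C@@]1(C)[C@H]2O[C@@]2(C)C=CC1O | intermediate
24 | potassium alkoxide of 23 | C/C(c1oc(OC)c(C)c(=O)c1C)=C\[C@@]1(C)[C@H]2O[C@@]2(C)C=CC1[O-].[K+] | intermediate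
25 | potassium enolate of 26 | [K+].[O-]C=C[C@H]1[C@]2(C)O[C@@H]2C(C)=C[C@@]1(C)c1oc(OC)c(C)c(=O)c1C | intermediate
26 | 2-[(1R,4R,5R,6S)-4-(6-methoxy-3,5-dimethyl-4-oxo-4H-pyran-2-yl)-2,4,6-trimethyl-7-oxabicyclo[4.1.0]hept-2-en-5-yl]acetaldehyde | O=CC[C@H]1[C@]2(C)O[C@@H]2C(C)=C[C@@]1(C)c1oc(OC)c(C)c(=O)c1C | intermediate
27 | α-(dimethylaminomethyl) derivative of 26 (Mannich base, new centre as a mixture) | CN(C)CC(C=O)[C@H]1[C@]2(C)O[C@@H]2C(C)=C[C@@]1(C)c1oc(OC)c(C)c(=O)c1C | intermediate
28 | 2-[(1R,4R,5S,6S)-4-(6-methoxy-3,5-dimethyl-4-oxo-4H-pyran-2-yl)-2,4,6-trimethyl-7-oxabicyclo[4.1.0]hept-2-en-5-yl]prop-2-enal | C=C(C=O)[C@H]1[C@]2(C)O[C@@H]2C(C)=C[C@@]1(C)c1oc(OC)c(C)c(=O)c1C | intermediate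
29 | pentan-3-one | CCC(=O)CC | starting material
30 | diisopinocampheylboron aldolate of 31 | C=C([C@H](OB([C@H]2C[C@H]3C[C@@H]([C@@H]2C)C3(C)C)[C@H]2C[C@H]3C[C@@H]([C@@H]2C)C3(C)C)[C@@H](C)C(=O)CC)[C@H]1[C@]2(C)O[C@@H]2C(C)=C[C@@]1(C)c1oc(OC)c(C)c(=O)c1C | intermediate
31 | 2-methoxy-3,5-dimethyl-6-[(1R,4R,5R,6S)-5-[(3R,4R)-3-hydroxy-4-methyl-5-oxohept-1-en-2-yl]-2,4,6-trimethyl-7-oxabicyclo[4.1.0]hept-2-en-4-yl]-4H-pyran-4-one | C=C([C@H](O)[C@@H](C)C(=O)CC)[C@H]1[C@]2(C)O[C@@H]2C(C)=C[C@@]1(C)c1oc(OC)c(C)c(=O)c1C | target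

## Summary

Total step count: 14. Longest linear sequence: 11 steps (steps 4 to 14); the pyrone (steps 1 to 3) joins at step 9.

Steps most likely to fail:

1. Step 12. The oxyanion may cause heterolytic cleavage to the pyrone-stabilised allyl anion and β-elimination of the oxirane instead of the sigmatropic shift. The fallback sets out from 23 and comes back at 26. Silylation of 23 (Et3SiCl, imidazole, DMF) would give the triethylsilyl ether F1. Heating F1 in degassed o-xylene at about 170 °C in base-washed glass should bring about a neutral siloxy-Cope rearrangement, with no anionic charge, to the silyl enol ether F2. Cleavage of F2 with Bu4NF and AcOH in THF at 0 °C would give 26.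

2. Step 6. The amide on the quaternary carbon may resist hydride attack or be reduced with C–O cleavage to the amine. The fallback sets out from 12 and comes back at 16, and also replaces steps 7 and 8. Oxalic acid in wet THF would hydrolyse the enol ether to the keto amide F3. I2 in THF–H2O should then give the iodolactone F4 by attack of the amide oxygen on the iodonium ion of the ring alkene, with loss of the auxiliary. i-Bu2AlH (CH2Cl2, −78 to 0 °C) would reduce lactone and ketone to the iodo triol F5. K2CO3 in MeOH would close the oxirane, necessarily cis to CH2OH, to give the epoxy diol F6. Dess–Martin oxidation of both hydroxyls of F6 gives 16.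

3. Step 9. The crowded aldolate may revert by retro-aldol cleavage or escape mesylation. The fallback sets out from 6 and 16 and comes back at 20. Lithiated 6 would be trapped with ClP(O)(OEt)2 to give the phosphonate F7. Horner–Wadsworth–Emmons olefination of 16 with F7 (NaH, THF, 0 °C to rt) should give 20 directly.

Further compounds

F1 | step 12 | triethylsilyl ether of 23 | C/C(c1oc(OC)c(C)c(=O)c1C)=C\[C@@]1(C)[C@H]2O[C@@]2(C)C=CC1O[Si](CC)(CC)CC
F2 | step 12 | triethylsilyl enol ether of 26 | CC[Si](CC)(CC)OC=C[C@H]1[C@]2(C)O[C@@H]2C(C)=C[C@@]1(C)c1oc(OC)c(C)c(=O)c1C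
F3 | step 6 | keto amide from enol ether hydrolysis of 12 | C[C@]1(C(=O)N2CCC[C@@H]2COC)C=C(C)CCC1=O
F4 | step 6 | bicyclic iodo γ-lactone (lactone oxygen on the methyl-bearing carbon, iodine anti to it) | O=C1O[C@@]2(C)CCC(=O)[C@]1(C)[C@@H]2I
F5 | step 6 | iodo triol from reduction of F4 (secondary carbinol as a mixture) | OC[C@@]1(C)[C@H](I)[C@@](C)(O)CCC1O
F6 | step 6 | epoxy diol (secondary carbinol as a mixture) | OC[C@@]1(C)[C@H]2O[C@@]2(C)CCC1O
F7 | step 9 | diethyl [1-(6-methoxy-3,5-dimethyl-4-oxo-4H-pyran-2-yl)ethyl]phosphonate | CCOP(=O)(OCC)C(C)c1oc(OC)c(C)c(=O)c1C
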